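**Retrosynthetic overview**
- The target is the selective diacetate of a (2Z)-hept-2-ene-1,5,6-triol, which comes from reductive opening of an α,β-unsaturated δ-lactone used as a temporary ring, with chain C1 held at the carboxyl level.
- The lactone is made in one pot from three components, a 2-cyclohexyl-buta-2,3-dienoate, 2-methyl-2-(triethylsilyloxy)propanal and a hydride, by a copper hydride reductive vinylogous aldol–lactonisation that forms the C4–C5 bond of the heptene chain.
- Enabling feature: the two acetoxy carbons are 1,5-related across the cis C2=C3 alkene, so O–C1–C2=C3–C4–C5–O is a ring-opened 5,6-dihydro-2H-pyran-2-one; with C1 as an ester, C4 becomes the nucleophilic γ-carbon of a dienolate and ring closure fixes the alkene geometry.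
- The allenoate comes from a cyclohexyl methyl ketone (alkyne, propargylic carbonate, carbonylation). The cyclohexane is the ring of (S)-carvone, whose single stereocentre relays the isopropenyl-bearing and quaternary centres in one conjugate addition–aldol event and is itself inverted later by equilibration.
- Ring order: the carbocycle is bought and never broken; the dihydropyranone is closed in step 12 and opened in step 13.

Key step: step 12

Assumption: the sense of induction of the CuOAc/DTBM-SEGPHOS catalyst with the aldehyde is set by the ligand enantiomer; the one that gives (6S)-20 is chosen by a trial run.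

**Step 1**
Reactants: 1 (S)-(+)-carvone
Product: 2 (5S)-5-acetyl-2-methylcyclohex-2-en-1-one
Conditions: O3 (1 equiv, indicator end point), CH2Cl2/MeOH, −78 °C; Me2S, −78 → 23 °C
Reagents that add atoms: ozone, O=[O+][O-]
Why: Chemoselective ozonolysis, in which the electron-rich 1,1-disubstituted alkene is cleaved much faster than the electron-poor enone alkene, while the neutral reductive work-up avoids enolisation of the new ketone that would racemise C5.

**Step 2**
Reactants: 2 (5S)-5-acetyl-2-methylcyclohex-2-en-1-one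
Product: 3 (5S)-2-methyl-5-(2-methyl-1,3-dioxolan-2-yl)cyclohex-2-en-1-one
Conditions: Me3SiOCH2CH2OSiMe3, Me3SiOTf (cat.), CH2Cl2, −78 °C; pyridine quench
Reagents that add atoms: 1,2-bis(trimethylsilyloxy)ethane, C[Si](C)(C)OCCO[Si](C)(C)C
Why: Silyl-triflate-catalysed ketalisation with a bis-silylated diol, which under aprotic conditions at low temperature is kinetically selective for the saturated methyl ketone over the conjugated carbonyl and does not enolise the stereocentre.

**Step 3**
Reactants: 3 (5S)-2-methyl-5-(2-methyl-1,3-dioxolan-2-yl)cyclohex-2-en-1-one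
Product: 5 (2S,3R,5S)-2-(1-hydroxyethyl)-2-methyl-5-(2-methyl-1,3-dioxolan-2-yl)-3-(prop-1-en-2-yl)cyclohexan-1-one as both carbinol epimers, via bromomagnesium enolate 4 (not isolated)
Conditions: CH2=C(CH3)MgBr, CuBr·SMe2 (10 mol %), THF, −78 → −40 °C; CH3CHO, −78 °C; cold aqueous NH4Cl
Reagents that add atoms: isopropenylmagnesium bromide, CC(=C)[Mg]Br; acetaldehyde, CC=O
Why: Copper-catalysed conjugate addition–aldol three-component coupling, in which the alkenyl group adds axially anti to the C5 substituent (3,5-trans) and the regiodefined enolate takes up acetaldehyde anti to the new C3 group, so that the quaternary C2 carries its two-carbon arm trans to the isopropenyl group.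

**Step 4**
Reactants: 5 (2S,3R,5S)-2-(1-hydroxyethyl)-2-methyl-5-(2-methyl-1,3-dioxolan-2-yl)-3-(prop-1-en-2-yl)cyclohexan-1-one
Product: 6 (2R,3R,5S)-2-ethenyl-2-methyl-5-(2-methyl-1,3-dioxolan-2-yl)-3-(prop-1-en-2-yl)cyclohexan-1-one
Conditions: Burgess reagent, toluene, 70 °C
Reagents that add atoms: none
Why: Burgess dehydration by syn elimination, where the only β-hydrogens sit on the methyl group so that only the terminal vinyl group can form and both carbinol epimers converge without touching a ring stereocentre.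

**Step 5**
Reactants: 6 (2R,3R,5S)-2-ethenyl-2-methyl-5-(2-methyl-1,3-dioxolan-2-yl)-3-(prop-1-en-2-yl)cyclohexan-1-one
Product: 7 2-[(1R,3R,4R)-4-ethenyl-4-methyl-3-(prop-1-en-2-yl)cyclohexyl]-2-methyl-1,3-dioxolane
Conditions: N2H4·H2O, KOH, diethylene glycol, 130 → 200 °C
Reagents that add atoms: none
Why: Wolff–Kishner reduction in the Huang–Minlon modification, which the base-stable ketal and the unactivated alkenes should survive and which cannot epimerise the quaternary α-carbon.

**Step 6**
Reactants: 7 2-[(1R,3R,4R)-4-ethenyl-4-methyl-3-(prop-1-en-2-yl)cyclohexyl]-2-methyl-1,3-dioxolane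
Product: 9 1-[(1S,3R,4R)-4-ethenyl-4-methyl-3-(prop-1-en-2-yl)cyclohexyl]ethan-1-one, via trans ketone 8 (not isolated)
Conditions: 1 M HCl, THF, 23 °C; NaOMe, MeOH, 23 °C; chromatography, minor epimer re-equilibrated
Reagents that add atoms: water, O
Why: Ketal hydrolysis followed by base-mediated epimerisation α to the ketone, where thermodynamic control should place the acetyl group equatorial and cis to the equatorial isopropenyl group, inverting the carvone-derived centre to the configuration the target needs.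

**Step 7**
Reactants: 9 1-[(1S,3R,4R)-4-ethenyl-4-methyl-3-(prop-1-en-2-yl)cyclohexyl]ethan-1-one
Product: 12 3-[(1S,3R,4R)-4-ethenyl-4-methyl-3-(prop-1-en-2-yl)cyclohexyl]prop-2-yn-1-ol, via enol phosphate 10 (not isolated), via lithium acetylide 11 (not isolated)
Conditions: LiN(i-Pr)2, THF, −78 °C; ClP(O)(OEt)2, −78 → 23 °C; LiN(i-Pr)2 (2.5 equiv), −78 → 0 °C; (CH2O)n, 0 → 23 °C
Reagents that add atoms: paraformaldehyde (as formaldehyde), C=O
Why: Kinetic enolisation at the methyl group, O-phosphorylation and amide-induced elimination of the enol phosphate give the acetylide, which is hydroxymethylated by formaldehyde, and the ring stereocentre becomes a non-acidic propargylic position.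

**Step 8**
Reactants: 12 3-[(1S,3R,4R)-4-ethenyl-4-methyl-3-(prop-1-en-2-yl)cyclohexyl]prop-2-yn-1-ol
Product: 13 methyl 3-[(1S,3R,4R)-4-ethenyl-4-methyl-3-(prop-1-en-2-yl)cyclohexyl]prop-2-yn-1-yl carbonate
Conditions: ClCO2Me, pyridine, CH2Cl2, 0 °C
Reagents that add atoms: methyl chloroformate, COC(=O)Cl
Why: Standard acylation of a primary alcohol with a chloroformate to give the mixed carbonate.

**Step 9**
Reactants: 13 methyl 3-[(1S,3R,4R)-4-ethenyl-4-methyl-3-(prop-1-en-2-yl)cyclohexyl]prop-2-yn-1-yl carbonate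
Product: 14 methyl 2-[(1S,3R,4R)-4-ethenyl-4-methyl-3-(prop-1-en-2-yl)cyclohexyl]buta-2,3-dienoate
Conditions: Pd2(dba)3·CHCl3 (2.5 mol %), PPh3 (10 mol %), CO (10 bar), MeOH, 40 °C
Reagents that add atoms: carbon monoxide, [C-]#[O+]
Why: Palladium-catalysed carbonylation of a propargylic carbonate, in which zerovalent palladium ionises the carbonate in an SN2′ sense, CO2 is lost to leave an allenylpalladium methoxide, and CO insertion with reductive elimination gives the 2-substituted allenoate carrying the carbonate's own methoxy group.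

**Step 10**
Reactants: 15 methyl 2-hydroxy-2-methylpropanoate
Product: 16 methyl 2-methyl-2-[(triethylsilyl)oxy]propanoate
Conditions: Et3SiOTf, 2,6-lutidine, CH2Cl2, 0 °C
Reagents that add atoms: triethylsilyl trifluoromethanesulfonate, CC[Si](CC)(CC)OS(=O)(=O)C(F)(F)F
Why: Silylation of a tertiary alcohol with a silyl triflate and a hindered pyridine base.

**Step 11**
Reactants: 16 methyl 2-methyl-2-[(triethylsilyl)oxy]propanoate
Product: 17 2-methyl-2-[(triethylsilyl)oxy]propanal
Conditions: i-Bu2AlH (1.05 equiv), CH2Cl2, −78 °C; aqueous potassium sodium tartrate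
Reagents that add atoms: none
Why: Partial reduction of an α-alkoxy ester with i-Bu2AlH, which stops at the aldehyde because the tetrahedral aluminium hemiacetal is stable at −78 °C.

**Step 12**
Reactants: 14 methyl 2-[(1S,3R,4R)-4-ethenyl-4-methyl-3-(prop-1-en-2-yl)cyclohexyl]buta-2,3-dienoate; 17 2-methyl-2-[(triethylsilyl)oxy]propanal
Product: 20 (6S)-3-[(1S,3R,4R)-4-ethenyl-4-methyl-3-(prop-1-en-2-yl)cyclohexyl]-6-{2-[(triethylsilyl)oxy]propan-2-yl}-5,6-dihydro-2H-pyran-2-one, via copper dienolate 18 (not isolated), via boryl aldolate 19 (not isolated)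
Conditions: CuOAc (5 mol %), DTBM-SEGPHOS (5 mol %, whichever enantiomer gives the (6S) product), PCy3 (5 mol %), pinacolborane (1.3 equiv), THF, 0 °C, slow addition of 17; then PPTS (cat.), 23 °C
Reagents that add atoms: none
Why: Proposed new method: a bisphosphine-ligated copper hydride made from CuOAc and pinacolborane adds hydride to the central allene carbon of 14 to give dienolate 18, whose unsubstituted γ-carbon (the former =CH2) attacks aldehyde 17 to form the C4–C5 bond of the heptene chain, and the (Z)-aldolate 19 closes onto the ester by acyl substitution (6-exo-trig lactonisation) with transfer of methoxide to boron. The closest known reaction type is the copper-hydride-catalysed enantioselective reductive vinylogous aldol reaction of allenic esters with ketones, which gives γ-cis adducts and δ-lactones, together with the copper–bisphosphine-catalysed direct vinylogous aldol–lactonisation of β,γ-unsaturated esters with aldehydes; new here are the aldehyde acceptor and the α-branched allenoate. The only new stereocentre (chain C5, pyranone C6) is set by the chiral bisphosphine on copper in the C–C bond-forming transition state, because the ring stereocentres are too remote to exert a useful bias. γ- over α-attack is secured by the fully substituted α-carbon bearing the cyclohexyl group, and the cis alkene is secured because allylic strain between that group and the vinyl terminus holds the dienolate s-cis and only the Z aldolate can lactonise. Chemoselectivity over direct aldehyde reduction rests on hydrocupration of the electron-poor allene being much faster than attack on the hindered α-quaternary aldehyde, helped by slow addition of 17, while the unactivated vinyl and isopropenyl groups should not react with the copper hydride at 0 °C.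

**Step 13**
Reactants: 20 (6S)-3-[(1S,3R,4R)-4-ethenyl-4-methyl-3-(prop-1-en-2-yl)cyclohexyl]-6-{2-[(triethylsilyl)oxy]propan-2-yl}-5,6-dihydro-2H-pyran-2-one
Product: 21 (2Z,5S)-2-[(1S,3R,4R)-4-ethenyl-4-methyl-3-(prop-1-en-2-yl)cyclohexyl]-6-methyl-6-[(triethylsilyl)oxy]hept-2-ene-1,5-diol
Conditions: i-Bu2AlH (4 equiv), CH2Cl2, −78 → 23 °C; aqueous potassium sodium tartrate
Reagents that add atoms: none
Why: 1,2-Reduction of the unsaturated lactone through the lactol and its open hydroxy-enal form, which removes the temporary ring and hands its cis geometry on as the Z alkene.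

**Step 14**
Reactants: 21 (2Z,5S)-2-[(1S,3R,4R)-4-ethenyl-4-methyl-3-(prop-1-en-2-yl)cyclohexyl]-6-methyl-6-[(triethylsilyl)oxy]hept-2-ene-1,5-diol
Product: 22 (2Z,5S)-2-[(1S,3R,4R)-4-ethenyl-4-methyl-3-(prop-1-en-2-yl)cyclohexyl]-6-methylhept-2-ene-1,5,6-triol
Conditions: Bu4NF, THF, 0 → 23 °C
Reagents that add atoms: none
Why: Fluoride-mediated desilylation, done before any ester is present so that neither silyl nor acyl migration can matter.

**Step 15**
Reactants: 22 (2Z,5S)-2-[(1S,3R,4R)-4-ethenyl-4-methyl-3-(prop-1-en-2-yl)cyclohexyl]-6-methylhept-2-ene-1,5,6-triol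
Product: 23 (2Z,5S)-2-[(1S,3R,4R)-4-ethenyl-4-methyl-3-(prop-1-en-2-yl)cyclohexyl]-6-hydroxy-6-methylhept-2-ene-1,5-diyl diacetate (the target)
Conditions: Ac2O (2.5 equiv), pyridine, DMAP (cat.), CH2Cl2, 0 °C
Reagents that add atoms: acetic anhydride, CC(=O)OC(C)=O
Why: Chemoselective acetylation, in which the primary and secondary hydroxyl groups are acylated while the tertiary alcohol should stay free under these mild conditions.

**Compound list**
1 | (S)-(+)-carvone, (5S)-2-methyl-5-(prop-1-en-2-yl)cyclohex-2-en-1-one | O=C1C[C@@H](C(=C)C)CC=C1C | starting material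
2 | (5S)-5-acetyl-2-methylcyclohex-2-en-1-one | O=C1C[C@@H](C(C)=O)CC=C1C | intermediate
3 | (5S)-2-methyl-5-(2-methyl-1,3-dioxolan-2-yl)cyclohex-2-en-1-one | O=C1C[C@@H](C2(C)OCCO2)CC=C1C | intermediate
4 | bromomagnesium (3R,5S)-2-methyl-5-(2-methyl-1,3-dioxolan-2-yl)-3-(prop-1-en-2-yl)cyclohex-1-en-1-olate | CC1=C(O[Mg]Br)C[C@@H](C2(C)OCCO2)C[C@@H]1C(=C)C | intermediate
5 | (2S,3R,5S)-2-(1-hydroxyethyl)-2-methyl-5-(2-methyl-1,3-dioxolan-2-yl)-3-(prop-1-en-2-yl)cyclohexan-1-one (both carbinol epimers) | CC(O)[C@@]1(C)C(=O)C[C@@H](C2(C)OCCO2)C[C@@H]1C(=C)C | intermediate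
6 | (2R,3R,5S)-2-ethenyl-2-methyl-5-(2-methyl-1,3-dioxolan-2-yl)-3-(prop-1-en-2-yl)cyclohexan-1-one | C=C[C@@]1(C)C(=O)C[C@@H](C2(C)OCCO2)C[C@@H]1C(=C)C | intermediate
7 | 2-[(1R,3R,4R)-4-ethenyl-4-methyl-3-(prop-1-en-2-yl)cyclohexyl]-2-methyl-1,3-dioxolane | C=C[C@@]1(C)CC[C@@H](C2(C)OCCO2)C[C@@H]1C(=C)C | intermediate
8 | 1-[(1R,3R,4R)-4-ethenyl-4-methyl-3-(prop-1-en-2-yl)cyclohexyl]ethan-1-one (acetyl trans to isopropenyl) | C=C[C@@]1(C)CC[C@@H](C(C)=O)C[C@@H]1C(=C)C | intermediate
9 | 1-[(1S,3R,4R)-4-ethenyl-4-methyl-3-(prop-1-en-2-yl)cyclohexyl]ethan-1-one (acetyl cis to isopropenyl) | C=C[C@@]1(C)CC[C@H](C(C)=O)C[C@@H]1C(=C)C | intermediate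
10 | diethyl 1-[(1S,3R,4R)-4-ethenyl-4-methyl-3-(prop-1-en-2-yl)cyclohexyl]ethenyl phosphate | C=C[C@@]1(C)CC[C@H](C(=C)OP(=O)(OCC)OCC)C[C@@H]1C(=C)C | intermediate
11 | {[(1S,3R,4R)-4-ethenyl-4-methyl-3-(prop-1-en-2-yl)cyclohexyl]ethynyl}lithium | C=C[C@@]1(C)CC[C@H](C#C[Li])C[C@@H]1C(=C)C | intermediate
12 | 3-[(1S,3R,4R)-4-ethenyl-4-methyl-3-(prop-1-en-2-yl)cyclohexyl]prop-2-yn-1-ol | C=C[C@@]1(C)CC[C@H](C#CCO)C[C@@H]1C(=C)C | intermediate
13 | methyl 3-[(1S,3R,4R)-4-ethenyl-4-methyl-3-(prop-1-en-2-yl)cyclohexyl]prop-2-yn-1-yl carbonate | C=C[C@@]1(C)CC[C@H](C#CCOC(=O)OC)C[C@@H]1C(=C)C | intermediate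
14 | methyl 2-[(1S,3R,4R)-4-ethenyl-4-methyl-3-(prop-1-en-2-yl)cyclohexyl]buta-2,3-dienoate | C=C[C@@]1(C)CC[C@H](C(=C=C)C(=O)OC)C[C@@H]1C(=C)C | intermediate
15 | methyl 2-hydroxy-2-methylpropanoate | COC(=O)C(C)(C)O | starting material
16 | methyl 2-methyl-2-[(triethylsilyl)oxy]propanoate | COC(=O)C(C)(C)O[Si](CC)(CC)CC | intermediate
17 | 2-methyl-2-[(triethylsilyl)oxy]propanal | O=CC(C)(C)O[Si](CC)(CC)CC | intermediate
18 | copper dienolate of methyl 2-[(1S,3R,4R)-4-ethenyl-4-methyl-3-(prop-1-en-2-yl)cyclohexyl]but-3-enoate (bisphosphine ligand omitted) | C=C[C@@]1(C)CC[C@H](C(C=C)=C(OC)O[Cu])C[C@@H]1C(=C)C | intermediate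
19 | methyl (2Z,5S)-2-[(1S,3R,4R)-4-ethenyl-4-methyl-3-(prop-1-en-2-yl)cyclohexyl]-6-methyl-5-[(4,4,5,5-tetramethyl-1,3,2-dioxaborolan-2-yl)oxy]-6-[(triethylsilyl)oxy]hept-2-enoate | C=C[C@@]1(C)CC[C@H](/C(=C/C[C@H](OB2OC(C)(C)C(C)(C)O2)C(C)(C)O[Si](CC)(CC)CC)C(=O)OC)C[C@@H]1C(=C)C | intermediate
20 | (6S)-3-[(1S,3R,4R)-4-ethenyl-4-methyl-3-(prop-1-en-2-yl)cyclohexyl]-6-{2-[(triethylsilyl)oxy]propan-2-yl}-5,6-dihydro-2H-pyran-2-one | C=C[C@@]1(C)CC[C@H](C2=CC[C@@H](C(C)(C)O[Si](CC)(CC)CC)OC2=O)C[C@@H]1C(=C)C | intermediate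
21 | (2Z,5S)-2-[(1S,3R,4R)-4-ethenyl-4-methyl-3-(prop-1-en-2-yl)cyclohexyl]-6-methyl-6-[(triethylsilyl)oxy]hept-2-ene-1,5-diol | C=C[C@@]1(C)CC[C@H](/C(=C/C[C@H](O)C(C)(C)O[Si](CC)(CC)CC)CO)C[C@@H]1C(=C)C | intermediate
22 | (2Z,5S)-2-[(1S,3R,4R)-4-ethenyl-4-methyl-3-(prop-1-en-2-yl)cyclohexyl]-6-methylhept-2-ene-1,5,6-triol | C=C[C@@]1(C)CC[C@H](/C(=C/C[C@H](O)C(C)(C)O)CO)C[C@@H]1C(=C)C | intermediate
23 | (2Z,5S)-2-[(1S,3R,4R)-4-ethenyl-4-methyl-3-(prop-1-en-2-yl)cyclohexyl]-6-hydroxy-6-methylhept-2-ene-1,5-diyl diacetate | C=C[C@@]1(C)CC[C@H](/C(=C/C[C@H](OC(C)=O)C(C)(C)O)COC(C)=O)C[C@@H]1C(=C)C | target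

**Step count**
Total: 15 steps. Longest linear sequence: 13 steps (steps 1–9 and 12–15); steps 10–11 make the aldehyde in a side branch.

**Steps most likely to fail**

1. Step 12 (Proposed new method). What may go wrong: the copper hydride reduces the aldehyde before the dienolate captures it, an E aldolate forms and stalls before ring closure, or the catalyst discriminates poorly between the faces of the hindered aldehyde. The fallback uses known chemistry, sets out from 17 and 9 and returns at 20. Aldehyde 17 is allylated by a Brown allylation with the Ipc2B(allyl) antipode that delivers the (S)-carbinol (Et2O, −78 °C; NaOH, H2O2) to give (3S)-2-methyl-2-[(triethylsilyl)oxy]hex-5-en-3-ol F1, which already contains the C4–C5 bond. Ketone 9 is converted with KN(SiMe3)2 and PhNTf2 (THF, −78 °C) into 1-[(1S,3R,4R)-4-ethenyl-4-methyl-3-(prop-1-en-2-yl)cyclohexyl]ethenyl trifluoromethanesulfonate F2, and palladium-catalysed hydroxycarbonylation (Pd(OAc)2, PPh3, CO, KOAc, DMF/H2O) gives 2-[(1S,3R,4R)-4-ethenyl-4-methyl-3-(prop-1-en-2-yl)cyclohexyl]prop-2-enoic acid F3. Yamaguchi esterification of the two pieces gives (3S)-2-methyl-2-[(triethylsilyl)oxy]hex-5-en-3-yl 2-[(1S,3R,4R)-4-ethenyl-4-methyl-3-(prop-1-en-2-yl)cyclohexyl]prop-2-enoate F4. Ring-closing metathesis with the second-generation Grubbs catalyst (toluene, 80 °C) then closes the same dihydropyranone 20; the hindered ring vinyl and isopropenyl groups should stay out of the metathesis.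

2. Step 5. What may go wrong: hydrazone formation stalls at the neopentyl-type carbonyl, or prolonged heating at 200 °C lets the 1,2-dialkenyl unit equilibrate by Cope rearrangement. The fallback sets out from 6 and returns at 7. Ketone 6 is condensed with TsNHNH2 (EtOH, 70 °C) to N′-[(2R,3R,5S)-2-ethenyl-2-methyl-5-(2-methyl-1,3-dioxolan-2-yl)-3-(prop-1-en-2-yl)cyclohexylidene]-4-methylbenzenesulfonohydrazide F5. This is reduced with catecholborane (CHCl3, 0 °C) and the adduct is decomposed with NaOAc·3H2O at reflux, so the oxygen is removed by hydride addition and diazene fragmentation below 70 °C instead of by hot base.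

3. Step 4. What may go wrong: a cationic 1,2-shift or a retro-aldol-type fragmentation competes with syn elimination at the neopentyl-type secondary sulfamate. The fallback sets out from 3 and returns at 6. The conjugate addition of step 3 is repeated, but enolate 4 is trapped with (phenylselanyl)acetaldehyde (−78 °C) as a vinyl cation equivalent to give (2S,3R,5S)-2-[1-hydroxy-2-(phenylselanyl)ethyl]-2-methyl-5-(2-methyl-1,3-dioxolan-2-yl)-3-(prop-1-en-2-yl)cyclohexan-1-one F6. MsCl and Et3N (CH2Cl2, 0 °C) then eliminate the hydroxyl and selanyl groups through the episelenonium ion to give vinyl ketone 6 without a free carbocation.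

**Further compounds**
F1 | step 12 | (3S)-2-methyl-2-[(triethylsilyl)oxy]hex-5-en-3-ol | C=CC[C@H](O)C(C)(C)O[Si](CC)(CC)CC
F2 | step 12 | 1-[(1S,3R,4R)-4-ethenyl-4-methyl-3-(prop-1-en-2-yl)cyclohexyl]ethenyl trifluoromethanesulfonate | C=C[C@@]1(C)CC[C@H](C(=C)OS(=O)(=O)C(F)(F)F)C[C@@H]1C(=C)C
F3 | step 12 | 2-[(1S,3R,4R)-4-ethenyl-4-methyl-3-(prop-1-en-2-yl)cyclohexyl]prop-2-enoic acid | C=C[C@@]1(C)CC[C@H](C(=C)C(=O)O)C[C@@H]1C(=C)C
F4 | step 12 | (3S)-2-methyl-2-[(triethylsilyl)oxy]hex-5-en-3-yl 2-[(1S,3R,4R)-4-ethenyl-4-methyl-3-(prop-1-en-2-yl)cyclohexyl]prop-2-enoate | C=C[C@@]1(C)CC[C@H](C(=C)C(=O)O[C@@H](CC=C)C(C)(C)O[Si](CC)(CC)CC)C[C@@H]1C(=C)C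
F5 | step 5 | N′-[(2R,3R,5S)-2-ethenyl-2-methyl-5-(2-methyl-1,3-dioxolan-2-yl)-3-(prop-1-en-2-yl)cyclohexylidene]-4-methylbenzenesulfonohydrazide | C=C[C@@]1(C)C(=NNS(=O)(=O)c2ccc(C)cc2)C[C@@H](C3(C)OCCO3)C[C@@H]1C(=C)C
F6 | step 4 | (2S,3R,5S)-2-[1-hydroxy-2-(phenylselanyl)ethyl]-2-methyl-5-(2-methyl-1,3-dioxolan-2-yl)-3-(prop-1-en-2-yl)cyclohexan-1-one | OC(C[Se]c1ccccc1)[C@@]1(C)C(=O)C[C@@H](C2(C)OCCO2)C[C@@H]1C(=C)C
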